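The target is a trans-2,3-diarylchroman-4-one whose ring D carries a chalcone arm to ring E. The plan cuts the pyran ring at O1–C2 and C3–C4: O1, C8a, C4a and C4 come from a ring A ortho-quinone methide, C2=C3 from an E-stilbene whose ring B hydroxyl, para to C2, makes the ring D-bearing carbon nucleophilic. A single chiral phosphoric acid-catalysed [4+2] thus closes the ring, forms both bonds and sets C2 and C3. Its partners are a MOM-protected salicyl alcohol and a stilbene with free ring B phenol, silylated ring D oxygen and a bromine for the later Heck attachment of ring E; C4 is oxidised afterwards.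

Key step: step 9

Assumption: the hand of the phosphoric acid that leads to the (2R,3S) series cannot be predicted with confidence for this pair of partners. TRIP, 3,3'-bis(2,4,6-triisopropylphenyl)-1,1'-binaphthyl-2,2'-diyl hydrogen phosphate, is to be used as whichever enantiomer delivers that series in an analytical run.

Design choices:
- The stilbene is assembled by a Heck reaction of a silylated bromostyrene and 4-iodophenol. The ring B phenol is then free from the outset and the base-labile aryl silyl ether never meets alkoxide or hydroxide.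
- Ring E is attached at the chroman stage, before C4 is oxidised, so that base and heat are applied only while no stereocentre is epimerisable or prone to ring opening.
- All five protecting groups (three MOM, TBS, acetate) fall in one acidic operation at the end.

Step 1
Reactants: 1 2,4-dihydroxybenzaldehyde
Product: 2 2-hydroxy-4-(methoxymethoxy)benzaldehyde
Conditions: MOMCl (1.05 equiv), K2CO3 (1.2 equiv), acetone, 0 °C → rt
Reagents that add atoms: chloromethyl methyl ether (MOMCl), COCCl
Why: Williamson-type O-alkylation; the 2-hydroxyl is locked in a hydrogen bond to the aldehyde and stays untouched under mild carbonate base, so only the more acidic 4-hydroxyl is alkylated.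

Step 2
Reactants: 2 2-hydroxy-4-(methoxymethoxy)benzaldehyde
Product: 3 2-(hydroxymethyl)-5-(methoxymethoxy)phenol
Conditions: NaBH4 (1.0 equiv), MeOH/THF, 0 °C; work-up at pH 7
Reagents that add atoms: none
Why: Borohydride reduction of an aryl aldehyde; the neutral work-up avoids premature ionisation of the acid-sensitive salicyl alcohol, which is used promptly.

Step 3
Reactants: 4 5-bromo-2-hydroxybenzaldehyde
Product: 5 4-bromo-2-ethenylphenol
Conditions: Ph3PCH3Br (2.3 equiv), KOt-Bu (2.3 equiv), THF, 0 °C → rt
Reagents that add atoms: methyltriphenylphosphonium bromide, C[P+](c1ccccc1)(c1ccccc1)c1ccccc1.[Br-]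
Why: Wittig methylenation; one equivalent of base is spent on the phenol and the non-stabilised ylide is reactive enough to add to the phenoxide-bearing aldehyde.

Step 4
Reactants: 5 4-bromo-2-ethenylphenol
Product: 6 (4-bromo-2-ethenylphenoxy)(tert-butyl)dimethylsilane
Conditions: TBSCl (1.2 equiv), imidazole (2.5 equiv), CH2Cl2, rt
Reagents that add atoms: tert-butyldimethylsilyl chloride (TBSCl), CC(C)(C)[Si](C)(C)Cl
Why: Imidazole-mediated silylation of a phenol; the silyl ether later keeps the ring D oxygen from acting as a strong donor or as a hydrogen-bond partner of the catalyst.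

Step 5
Reactants: 6 (4-bromo-2-ethenylphenoxy)(tert-butyl)dimethylsilane and 7 4-iodophenol
Product: 8 4-[(E)-2-[5-bromo-2-(tert-butyldimethylsilyloxy)phenyl]ethenyl]phenol
Conditions: Pd(OAc)2 (3 mol%), Bu4NCl (1 equiv), Et3N (2.5 equiv), DMF, 60 °C
Reagents that add atoms: none
Why: Mizoroki–Heck reaction; without phosphine, zerovalent palladium inserts into the C–I bond of 7 far faster than into the electron-rich C–Br bond, arylation occurs at the terminal alkene carbon, and syn β-hydride elimination should give the E-stilbene with the ring B phenol already free.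

Step 6
Reactants: 1 2,4-dihydroxybenzaldehyde
Product: 9 2,4-bis(methoxymethoxy)benzaldehyde
Conditions: NaH (2.5 equiv), MOMCl (2.5 equiv), DMF, 0 °C → rt
Reagents that add atoms: chloromethyl methyl ether (MOMCl), COCCl
Why: Williamson-type double O-alkylation; full deprotonation by hydride also brings the hydrogen-bonded 2-hydroxyl into reaction.

Step 7
Reactants: 9 2,4-bis(methoxymethoxy)benzaldehyde
Product: 10 1-[2,4-bis(methoxymethoxy)phenyl]prop-2-en-1-ol (racemic)
Conditions: CH2=CHMgBr (1.2 equiv), THF, −78 → 0 °C; aq. NH4Cl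
Reagents that add atoms: vinylmagnesium bromide, C=C[Mg]Br
Why: Grignard 1,2-addition to an aryl aldehyde; the new carbinol centre forms as a racemate, which is of no consequence because it is oxidised in step 8.

Step 8
Reactants: 10 1-[2,4-bis(methoxymethoxy)phenyl]prop-2-en-1-ol
Product: 11 1-[2,4-bis(methoxymethoxy)phenyl]prop-2-en-1-one
Conditions: activated MnO2 (10 equiv), CH2Cl2, rt; filtered, trace BHT, used at once
Reagents that add atoms: none
Why: MnO2 oxidation of an alcohol that is both benzylic and allylic; neutral heterogeneous conditions and a filtration-only work-up suit the polymerisation-prone aryl vinyl ketone.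

Step 9
Reactants: 3 2-(hydroxymethyl)-5-(methoxymethoxy)phenol and 8 4-[(E)-2-[5-bromo-2-(tert-butyldimethylsilyloxy)phenyl]ethenyl]phenol
Product: 14 4-[(2R,3S)-3-[5-bromo-2-(tert-butyldimethylsilyloxy)phenyl]-7-(methoxymethoxy)chroman-2-yl]phenol, via ortho-quinone methide 12 (not isolated), via para-quinone methide 13 (not isolated)
Conditions: the appropriate enantiomer of TRIP (10 mol%), 3 Å MS, PhMe/CH2Cl2, 0 °C → rt; 3 (1.3 equiv) added over 6 h to 8
Reagents that add atoms: none
Why: The phosphoric acid protonates the benzylic hydroxyl of 3 and, pushed by the para MOM-oxy group, water leaves to give ortho-quinone methide 12, which stays hydrogen-bonded to the P–OH while the phosphoryl oxygen holds the free phenol of 8. The alkene carbon of 8 that carries ring D, the vinylogous enol position of the ring B phenol, adds to the methylene of 12 (C3–C4), and the resulting para-quinone methide 13 is captured at its exocyclic carbon by the ring A phenol oxygen (O1–C2). The closest known reaction type is the chiral phosphoric acid-catalysed oxa-[4+2] (stepwise Michael/oxa-Michael, formally an inverse-demand hetero-Diels–Alder reaction) of ortho-hydroxybenzyl alcohols and hydroxystyrenes, here applied to a β-aryl hydroxystyrene and a quinone methide unsubstituted at its methylene. The pyran ring closes by 6-exo-trig attack of oxygen on the quinone methide carbon. C3 is fixed in the C–C bond-forming event, where the chiral phosphate bound to both partners selects the alkene face, and C2 follows from C3 because the ring closure is reversible through 13 and settles in the trans-diequatorial chroman, the E-geometry of 8 pointing the same way. The step needs regioselectivity (ring B at C2, ring D at C3), secured by the free para-hydroxyl of ring B against the silylated, bromine-deactivated ring D, and cross-selectivity over self-condensation of 3, secured by slow addition of 3.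

Step 10
Reactants: 14 4-[(2R,3S)-3-[5-bromo-2-(tert-butyldimethylsilyloxy)phenyl]-7-(methoxymethoxy)chroman-2-yl]phenol
Product: 15 4-[(2R,3S)-3-[5-bromo-2-(tert-butyldimethylsilyloxy)phenyl]-7-(methoxymethoxy)chroman-2-yl]phenyl acetate
Conditions: Ac2O (1.5 equiv), pyridine, DMAP (5 mol%), CH2Cl2, 0 °C → rt
Reagents that add atoms: acetic anhydride, CC(=O)OC(C)=O
Why: O-acylation of the only free phenol; the acetate removes the donor that would invite hydride loss at C2 under DDQ and conjugate addition of the phenol to the enone in the Heck step.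

Step 11
Reactants: 15 4-[(2R,3S)-3-[5-bromo-2-(tert-butyldimethylsilyloxy)phenyl]-7-(methoxymethoxy)chroman-2-yl]phenyl acetate and 11 1-[2,4-bis(methoxymethoxy)phenyl]prop-2-en-1-one
Product: 16 4-[(2R,3S)-3-[5-[(E)-3-[2,4-bis(methoxymethoxy)phenyl]-3-oxoprop-1-enyl]-2-(tert-butyldimethylsilyloxy)phenyl]-7-(methoxymethoxy)chroman-2-yl]phenyl acetate
Conditions: 11 (1.5 equiv), Pd2(dba)3 (2.5 mol%), [HP(t-Bu)3]BF4 (6 mol%), Cy2NMe (1.5 equiv), 1,4-dioxane, rt → 45 °C
Reagents that add atoms: none
Why: Mizoroki–Heck reaction; zerovalent palladium carrying the bulky electron-rich phosphine inserts into the electron-rich C–Br bond near room temperature, the aryl group adds to the terminal carbon of enone 11, and syn β-hydride elimination gives the E-enone, while the hindered amine does not add to 11 and the chroman has no base-labile stereocentre.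

Step 12
Reactants: 16 4-[(2R,3S)-3-[5-[(E)-3-[2,4-bis(methoxymethoxy)phenyl]-3-oxoprop-1-enyl]-2-(tert-butyldimethylsilyloxy)phenyl]-7-(methoxymethoxy)chroman-2-yl]phenyl acetate
Product: 17 4-[(2R,3R)-3-[5-[(E)-3-[2,4-bis(methoxymethoxy)phenyl]-3-oxoprop-1-enyl]-2-(tert-butyldimethylsilyloxy)phenyl]-4-hydroxy-7-(methoxymethoxy)chroman-2-yl]phenyl acetate (both C4 epimers)
Conditions: DDQ (1.5 equiv), CH2Cl2/H2O (10:1), 0 °C → rt
Reagents that add atoms: water, O
Why: Benzylic oxidation by hydride abstraction (DDQ oxidation at C4 of a flavan); the C4 cation is stabilised by the para 7-oxygen and by O1 whereas C2–H next to the acetoxyphenyl ring is not comparably activated, water captures the cation mainly anti to the C3 aryl group, and because the new C4 centre is erased in step 13 both epimers (and any 18 from over-oxidation) are carried on.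

Step 13
Reactants: 17 4-[(2R,3R)-3-[5-[(E)-3-[2,4-bis(methoxymethoxy)phenyl]-3-oxoprop-1-enyl]-2-(tert-butyldimethylsilyloxy)phenyl]-4-hydroxy-7-(methoxymethoxy)chroman-2-yl]phenyl acetate
Product: 18 4-[(2R,3S)-3-[5-[(E)-3-[2,4-bis(methoxymethoxy)phenyl]-3-oxoprop-1-enyl]-2-(tert-butyldimethylsilyloxy)phenyl]-7-(methoxymethoxy)-4-oxochroman-2-yl]phenyl acetate
Conditions: Dess–Martin periodinane (1.3 equiv), pyridine (3 equiv), CH2Cl2, 0 °C → rt
Reagents that add atoms: none
Why: Dess–Martin oxidation of a secondary benzylic alcohol under pyridine buffering; C2 is untouched, and C3, now α to the ketone, already sits in the thermodynamically preferred trans arrangement, so any enolisation returns the same isomer.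

Step 14
Reactants: 18 4-[(2R,3S)-3-[5-[(E)-3-[2,4-bis(methoxymethoxy)phenyl]-3-oxoprop-1-enyl]-2-(tert-butyldimethylsilyloxy)phenyl]-7-(methoxymethoxy)-4-oxochroman-2-yl]phenyl acetate
Product: 19 (2R,3S)-3-[5-[(E)-3-(2,4-dihydroxyphenyl)-3-oxoprop-1-enyl]-2-hydroxyphenyl]-7-hydroxy-2-(4-hydroxyphenyl)chroman-4-one
Conditions: HCl (1.25 M in MeOH), THF co-solvent, 40 °C
Reagents that add atoms: none
Why: Acid-catalysed methanolysis removes all five protecting groups in one operation (acetal exchange of the three MOM ethers, transesterification of the aryl acetate, solvolysis of the aryl silyl ether); acid is preferred to base or fluoride because retro-oxa-Michael opening of the chromanone, which would scramble C2, is a base-promoted process, and the mild temperature should keep the 2'-hydroxychalcone from cyclising.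

Compound list
1 | 2,4-dihydroxybenzaldehyde | O=Cc1ccc(O)cc1O | starting material
2 | 2-hydroxy-4-(methoxymethoxy)benzaldehyde | O=Cc1ccc(OCOC)cc1O | intermediate
3 | 2-(hydroxymethyl)-5-(methoxymethoxy)phenol | OCc1ccc(OCOC)cc1O | intermediate
4 | 5-bromo-2-hydroxybenzaldehyde | O=Cc1cc(Br)ccc1O | starting material
5 | 4-bromo-2-ethenylphenol | C=Cc1cc(Br)ccc1O | intermediate
6 | (4-bromo-2-ethenylphenoxy)(tert-butyl)dimethylsilane | C=Cc1cc(Br)ccc1O[Si](C)(C)C(C)(C)C | intermediate
7 | 4-iodophenol | Oc1ccc(I)cc1 | starting material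
8 | 4-[(E)-2-[5-bromo-2-(tert-butyldimethylsilyloxy)phenyl]ethenyl]phenol | Oc1ccc(/C=C/c2cc(Br)ccc2O[Si](C)(C)C(C)(C)C)cc1 | intermediate
9 | 2,4-bis(methoxymethoxy)benzaldehyde | O=Cc1ccc(OCOC)cc1OCOC | intermediate
10 | 1-[2,4-bis(methoxymethoxy)phenyl]prop-2-en-1-ol, racemic | C=CC(O)c1ccc(OCOC)cc1OCOC | intermediate
11 | 1-[2,4-bis(methoxymethoxy)phenyl]prop-2-en-1-one | C=CC(=O)c1ccc(OCOC)cc1OCOC | intermediate
12 | 3-(methoxymethoxy)-6-methylidenecyclohexa-2,4-dien-1-one (ortho-quinone methide, not isolated) | C=C1C=CC(OCOC)=CC1=O | intermediate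
13 | 4-[(2R)-2-[5-bromo-2-(tert-butyldimethylsilyloxy)phenyl]-3-[2-hydroxy-4-(methoxymethoxy)phenyl]propylidene]cyclohexa-2,5-dien-1-one (para-quinone methide, not isolated) | O=C1C=CC(=C[C@@H](Cc2ccc(OCOC)cc2O)c2cc(Br)ccc2O[Si](C)(C)C(C)(C)C)C=C1 | intermediate
14 | 4-[(2R,3S)-3-[5-bromo-2-(tert-butyldimethylsilyloxy)phenyl]-7-(methoxymethoxy)chroman-2-yl]phenol (trans) | CC(C)(C)[Si](C)(C)Oc1ccc(Br)cc1[C@@H]3Cc4ccc(OCOC)cc4O[C@H]3c5ccc(O)cc5 | intermediate
15 | 4-[(2R,3S)-3-[5-bromo-2-(tert-butyldimethylsilyloxy)phenyl]-7-(methoxymethoxy)chroman-2-yl]phenyl acetate | CC(C)(C)[Si](C)(C)Oc1ccc(Br)cc1[C@@H]3Cc4ccc(OCOC)cc4O[C@H]3c5ccc(OC(C)=O)cc5 | intermediate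
16 | 4-[(2R,3S)-3-[5-[(E)-3-[2,4-bis(methoxymethoxy)phenyl]-3-oxoprop-1-enyl]-2-(tert-butyldimethylsilyloxy)phenyl]-7-(methoxymethoxy)chroman-2-yl]phenyl acetate | CC(C)(C)[Si](C)(C)Oc1ccc(/C=C/C(=O)c6ccc(OCOC)cc6OCOC)cc1[C@@H]3Cc4ccc(OCOC)cc4O[C@H]3c5ccc(OC(C)=O)cc5 | intermediate
17 | 4-[(2R,3R)-3-[5-[(E)-3-[2,4-bis(methoxymethoxy)phenyl]-3-oxoprop-1-enyl]-2-(tert-butyldimethylsilyloxy)phenyl]-4-hydroxy-7-(methoxymethoxy)chroman-2-yl]phenyl acetate, both C4 epimers (C4 left undefined) | CC(C)(C)[Si](C)(C)Oc1ccc(/C=C/C(=O)c6ccc(OCOC)cc6OCOC)cc1[C@@H]3C(O)c4ccc(OCOC)cc4O[C@H]3c5ccc(OC(C)=O)cc5 | intermediate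
18 | 4-[(2R,3S)-3-[5-[(E)-3-[2,4-bis(methoxymethoxy)phenyl]-3-oxoprop-1-enyl]-2-(tert-butyldimethylsilyloxy)phenyl]-7-(methoxymethoxy)-4-oxochroman-2-yl]phenyl acetate | CC(C)(C)[Si](C)(C)Oc1ccc(/C=C/C(=O)c6ccc(OCOC)cc6OCOC)cc1[C@@H]3C(=O)c4ccc(OCOC)cc4O[C@H]3c5ccc(OC(C)=O)cc5 | intermediate
19 | (2R,3S)-3-[5-[(E)-3-(2,4-dihydroxyphenyl)-3-oxoprop-1-enyl]-2-hydroxyphenyl]-7-hydroxy-2-(4-hydroxyphenyl)chroman-4-one | O=C(/C=C/c1ccc(O)c([C@@H]2C(=O)c3ccc(O)cc3O[C@H]2c2ccc(O)cc2)c1)c1ccc(O)cc1O | target

Total step count: 14. Longest linear sequence: 9 steps (steps 3, 4, 5, 9, 10, 11, 12, 13, 14).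

Steps most likely to fail

Step 9. The quinone methide may be consumed by Friedel–Crafts self-condensation of electron-rich 3 before it meets the hindered 1,2-disubstituted alkene. Facial discrimination may also be poor, because the hydroxyl that anchors the catalyst is remote from the reacting carbon. The fallback sets out from 3 and 8 and gives up asymmetric induction in favour of resolution. The two partners are combined under an achiral, stronger Brønsted acid (diphenyl phosphate, 10 mol%, toluene, rt → 50 °C), where only reactivity and the thermodynamic trans preference matter, to give the racemic trans-chroman F1. Its enantiomers are separated by preparative chromatography on a chiral stationary phase (supercritical CO2/MeOH, amylose tris(3,5-dimethylphenylcarbamate)). The (2R,3S) enantiomer is 14, where the route is rejoined.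

Step 12. The C4 cation may lose the C3 proton faster than water adds; this would give the 2,3-diaryl-2H-chromene, which DDQ oxidises further with loss of C3. The fallback sets out from 15 and moves the oxidation onto a neutral quinone methide pathway. The ring A MOM ether alone is cleaved (ZnBr2, n-PrSH, CH2Cl2, 0 °C; aryl acetate and aryl silyl ether are expected to survive) to give the 7-hydroxychroman F2. As a para-alkylphenol, F2 is oxidised by DDQ (2.2 equiv, 1,4-dioxane/H2O, 0 °C → rt) through its quinone methide and the hydrated intermediate directly to the 7-hydroxychroman-4-one F3. The resulting acylphenol resists further oxidation. F3 is coupled with 11 under the conditions of step 11 to give the chalcone F4; its para-acyl phenoxide is a poor nucleophile towards the enone. Methanolic HCl as in step 14 then gives 19, where the route is rejoined.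

Step 11. Polymerisation of the aryl vinyl ketone, or its loss by conjugate addition under the basic conditions, may outpace oxidative addition into the electron-rich aryl bromide. The fallback sets out from 15 and separates the two events. A base-free Stille coupling (tributyl(vinyl)stannane, Pd(PPh3)4, toluene, 100 °C) gives the vinylarene F5. Olefin cross-metathesis of F5 with 11 (second-generation Grubbs catalyst RuCl2(=CHPh)(PCy3)(H2IMes), CH2Cl2, 40 °C) then joins a fast-reacting styrene-type alkene to the slower enone under neutral conditions and should give the E-enone 16, where the route is rejoined.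

Further compounds
F1 | step 9 | racemic trans-chroman, equimolar 14 and its mirror image | CC(C)(C)[Si](C)(C)Oc1ccc(Br)cc1[C@@H]3Cc4ccc(OCOC)cc4O[C@H]3c5ccc(O)cc5.CC(C)(C)[Si](C)(C)Oc1ccc(Br)cc1[C@H]3Cc4ccc(OCOC)cc4O[C@@H]3c5ccc(O)cc5
F2 | step 12 | 4-[(2R,3S)-3-[5-bromo-2-(tert-butyldimethylsilyloxy)phenyl]-7-hydroxychroman-2-yl]phenyl acetate | CC(C)(C)[Si](C)(C)Oc1ccc(Br)cc1[C@@H]3Cc4ccc(O)cc4O[C@H]3c5ccc(OC(C)=O)cc5
F3 | step 12 | 4-[(2R,3S)-3-[5-bromo-2-(tert-butyldimethylsilyloxy)phenyl]-7-hydroxy-4-oxochroman-2-yl]phenyl acetate | CC(C)(C)[Si](C)(C)Oc1ccc(Br)cc1[C@@H]3C(=O)c4ccc(O)cc4O[C@H]3c5ccc(OC(C)=O)cc5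
F4 | step 12 | 4-[(2R,3S)-3-[5-[(E)-3-[2,4-bis(methoxymethoxy)phenyl]-3-oxoprop-1-enyl]-2-(tert-butyldimethylsilyloxy)phenyl]-7-hydroxy-4-oxochroman-2-yl]phenyl acetate | CC(C)(C)[Si](C)(C)Oc1ccc(/C=C/C(=O)c6ccc(OCOC)cc6OCOC)cc1[C@@H]3C(=O)c4ccc(O)cc4O[C@H]3c5ccc(OC(C)=O)cc5
F5 | step 11 | 4-[(2R,3S)-3-[2-(tert-butyldimethylsilyloxy)-5-ethenylphenyl]-7-(methoxymethoxy)chroman-2-yl]phenyl acetate | CC(C)(C)[Si](C)(C)Oc1ccc(C=C)cc1[C@@H]3Cc4ccc(OCOC)cc4O[C@H]3c5ccc(OC(C)=O)cc5
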